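The target is read as (3R,4S)-3-[(3R)-3,5-dihydroxy-2,2-dimethylchroman-6-yl]chromane-4,7-diol, a 3,4-trans isoflavan-4-ol with an R carbinol in the dimethylpyran ring.

## Retrosynthetic overview

1. Target 15 comes from debenzylation and a reagent-controlled ketone reduction (sets C4) of the (3R)-2'-hydroxyisoflavanone 13.
2. Key disconnection C3–C4: the A-ring aldehyde carbon, turned into a carbene-bound acyl anion, adds intramolecularly to the methide carbon of a B-ring o-quinone methide 12. Both carbons are natural acceptors, and this step sets C3.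
3. The o-quinone methide precursor 11 (2-(1-sulfonylalkyl)phenol) comes from aryloxy alcohol 9. Compound 9 comes from phenol 7 and aryl oxirane 8 (O1–C2 bond), with C2 supplied by a sulfur ylide.
4. B-ring aldehyde 6 comes from Jacobsen epoxidation and benzylic hydrogenolysis (sets the pyran carbinol) of chromene 3, made from 2,4-dihydroxybenzaldehyde and prenal.
5. Ring order: the dimethylpyran ring is formed first, and the chromanone ring C is closed last, in the key step.

Assumption: the triazolium antipode that gives 3R in step 7 is fixed by one test run (both antipodes are sold), and because the pyran carbinol is already present the C3 epimers are diastereomers whose ratio is read directly by NMR.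

## Route

**Step 1**
Reactants: 1 2,4-dihydroxybenzaldehyde; 2 3-methylbut-2-enal (prenal)
Product: 3 5-hydroxy-2,2-dimethyl-2H-chromene-6-carbaldehyde
Conditions: ethylenediammonium diacetate (10 mol %), toluene, reflux, Dean–Stark
Reagents that add atoms: none
Why: Formal [3+3] chromenylation (Knoevenagel-type C-alkylation at C3 between the two oxygens, loss of water, oxa-6π electrocyclisation); the 2-OH is tied up in a hydrogen bond to CHO, so the 4-OH closes the pyran and only the angular 5-hydroxy-6-formyl isomer forms.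

**Step 2**
Reactants: 3 5-hydroxy-2,2-dimethyl-2H-chromene-6-carbaldehyde
Product: 4 5-(methoxymethoxy)-2,2-dimethyl-2H-chromene-6-carbaldehyde
Conditions: NaH, MOMCl, DMF, 0 °C → rt
Reagents that add atoms: chloromethyl methyl ether (MOMCl), COCCl
Why: Williamson-type O-alkylation of the sodium phenoxide; the acetal survives hypochlorite, hydrogenation, ylide and phenoxide, and masks a phenol that would otherwise disturb the Mn catalyst and intercept the ylide adduct in step 5.

**Step 3**
Reactants: 4 5-(methoxymethoxy)-2,2-dimethyl-2H-chromene-6-carbaldehyde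
Product: 5 (3R,4R)-3,4-epoxy-5-(methoxymethoxy)-2,2-dimethylchromane-6-carbaldehyde
Conditions: (R,R)-Jacobsen Mn(salen)Cl (4 mol %), 4-phenylpyridine N-oxide (20 mol %), aq NaOCl (pH 11.3), CH2Cl2, 0 °C
Reagents that add atoms: sodium hypochlorite, [Na+].[O-]Cl
Why: Jacobsen–Katsuki epoxidation, for which cis-configured 2,2-dimethylchromenes are the best substrate class; the (R,R)-complex gives the (3R,4R)-epoxide and so fixes the later carbinol as R, and the 6-formyl group tames the donor oxygens so the benzylic epoxide can be handled.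

**Step 4**
Reactants: 5 (3R,4R)-3,4-epoxy-5-(methoxymethoxy)-2,2-dimethylchromane-6-carbaldehyde
Product: 6 (3R)-3-hydroxy-5-(methoxymethoxy)-2,2-dimethylchromane-6-carbaldehyde
Conditions: H2 (1 atm), 10% Pd/C, solid NaHCO3, EtOAc, rt, stopped after 1 equiv H2
Reagents that add atoms: none
Why: Hydrogenolysis of the benzylic C4–O bond of the epoxide, which is much faster than reduction of an electron-rich aryl aldehyde (as in routine debenzylation of benzyloxybenzaldehydes); the C3–O bond is not touched, so 3R is retained.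

**Step 5**
Reactants: 6 (3R)-3-hydroxy-5-(methoxymethoxy)-2,2-dimethylchromane-6-carbaldehyde; 7 4-(benzyloxy)-2-hydroxybenzaldehyde
Product: 9 4-(benzyloxy)-2-{2-hydroxy-2-[(3R)-3-hydroxy-5-(methoxymethoxy)-2,2-dimethylchroman-6-yl]ethoxy}benzaldehyde (both carbinol epimers), via aryl oxirane 8 (not isolated)
Conditions: Me3SI (1.2 equiv), NaH (2.3 equiv), DMSO–THF, 0 °C → rt, 1 h; then 7 (1.2 equiv), 70 °C; aq NH4Cl
Reagents that add atoms: trimethylsulfonium iodide, C[S+](C)C.[I-]
Why: Corey–Chaykovsky methylene transfer gives the silica-labile electron-rich styrene oxide, the acidic phenol 7 then quenches leftover ylide and base faster than its aldehyde can react, and its phenoxide opens the oxirane by SN2 at the unhindered CH2; the new carbinol centre forms as a mixture, which does not matter because it becomes planar in step 7.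

**Step 6**
Reactants: 9 4-(benzyloxy)-2-{2-hydroxy-2-[(3R)-3-hydroxy-5-(methoxymethoxy)-2,2-dimethylchroman-6-yl]ethoxy}benzaldehyde
Product: 11 4-(benzyloxy)-2-{2-[(3R)-3,5-dihydroxy-2,2-dimethylchroman-6-yl]-2-(4-methylbenzenesulfonyl)ethoxy}benzaldehyde (both sulfone epimers), via MOM-protected sulfone 10 (not isolated)
Conditions: p-TolSO2H (4 equiv), CH2Cl2, rt, 2 h; then TFA (10 vol %), 0 °C → rt
Reagents that add atoms: p-toluenesulfinic acid, Cc1ccc(cc1)S(=O)O
Why: SN1 substitution, in which only the 2,4-dioxygenated benzylic alcohol ionises under the sulfinic acid and is captured at sulfur, followed by acidolysis of the aryl MOM acetal with excess sulfinic acid scavenging the methoxymethyl cation; substituting first removes the neighbouring OH that could otherwise close a 1,3-benzodioxine.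

**Step 7 (key step)**
Reactants: 11 4-(benzyloxy)-2-{2-[(3R)-3,5-dihydroxy-2,2-dimethylchroman-6-yl]-2-(4-methylbenzenesulfonyl)ethoxy}benzaldehyde
Product: 13 (3R)-7-(benzyloxy)-3-[(3R)-3,5-dihydroxy-2,2-dimethylchroman-6-yl]chroman-4-one, via ortho-quinone methide 12 (not isolated)
Conditions: (5aS,10bR)-aminoindanol-derived N-C6F5 triazolium BF4 (15 mol %), iPr2NEt (2 equiv), 4 Å MS, toluene, 0 °C
Reagents that add atoms: none
Why: Proposed new method: an asymmetric intramolecular Stetter reaction whose Michael acceptor is an o-quinone methide released in situ: the amine deprotonates the phenol of 11 and sulfinate leaves (E1cB) to give 12, whose exocyclic C=C–C=O unit has the ArO–CH2–CH=C–C=O connectivity of classical Stetter substrates, while the triazolylidene converts the aldehyde carbon into a nucleophilic enaminol (acyl anion equivalent) that attacks the methide carbon 6-exo-trig, rearomatisation of ring B makes the addition irreversible, and collapse of the adduct frees the carbene and the ketone; the indane wall of the carbene blocks one face of the enaminol so that one face of the (E)-methide is attacked and C3 is set as R, and the weak amine base in toluene at 0 °C limits epimerisation; the closest known reaction types are the enantioselective intramolecular Stetter cyclisation of salicylaldehyde-derived enoates to 3-substituted chroman-4-ones, the addition of azolium-derived acyl anions to o- and p-quinone methides, and the base-induced release of o-quinone methides from 2-(1-sulfonylalkyl)phenols.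

**Step 8**
Reactants: 13 (3R)-7-(benzyloxy)-3-[(3R)-3,5-dihydroxy-2,2-dimethylchroman-6-yl]chroman-4-one
Product: 14 (3R,4S)-7-(benzyloxy)-3-[(3R)-3,5-dihydroxy-2,2-dimethylchroman-6-yl]chroman-4-ol
Conditions: (R)-Me-CBS (0.5 equiv), BH3·SMe2 (4 equiv), THF, −30 → 0 °C; MeOH, then pH 7 buffer
Reagents that add atoms: none
Why: Corey–Bakshi–Shibata reduction, in which the (R)-oxazaborolidine treats the fused aryl ring as the large group and gives the 4S carbinol as it does for aryl alkyl ketones; on the 3R ketone this is the axial attack that chromanones already prefer with small boranes, so the 3,4-trans alcohol results, the non-basic medium leaves C3 untouched, and the acid-free work-up avoids pterocarpan closure.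

**Step 9**
Reactants: 14 (3R,4S)-7-(benzyloxy)-3-[(3R)-3,5-dihydroxy-2,2-dimethylchroman-6-yl]chroman-4-ol
Product: 15 (3R,4S)-3-[(3R)-3,5-dihydroxy-2,2-dimethylchroman-6-yl]chromane-4,7-diol (target)
Conditions: H2 (1 atm), 10% Pd/C, solid NaHCO3, THF–EtOH, rt, stopped at full conversion
Reagents that add atoms: none
Why: Hydrogenolysis of the aryl benzyl ether under neutral conditions; isoflavan-4-ols are themselves the end point of neutral Pd/C hydrogenation of isoflavones, so the 4-OH survives, no acid is present to close the pterocarpan, and no stereocentre is touched.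

## Compound list

| No. | Name | SMILES | Role |
|---|---|---|---|
| 1 | 2,4-dihydroxybenzaldehyde | O=Cc1ccc(O)cc1O | starting material |
| 2 | 3-methylbut-2-enal | CC(C)=CC=O | starting material |
| 3 | 5-hydroxy-2,2-dimethyl-2H-chromene-6-carbaldehyde | CC1(C)C=Cc2c(O1)ccc(C=O)c2O | intermediate |
| 4 | 5-(methoxymethoxy)-2,2-dimethyl-2H-chromene-6-carbaldehyde | CC1(C)C=Cc2c(O1)ccc(C=O)c2OCOC | intermediate |
| 5 | (3R,4R)-3,4-epoxy-5-(methoxymethoxy)-2,2-dimethylchromane-6-carbaldehyde | CC1(C)Oc2ccc(C=O)c(OCOC)c2[C@H]3O[C@@H]13 | intermediate |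
| 6 | (3R)-3-hydroxy-5-(methoxymethoxy)-2,2-dimethylchromane-6-carbaldehyde | CC1(C)Oc2ccc(C=O)c(OCOC)c2C[C@H]1O | intermediate |
| 7 | 4-(benzyloxy)-2-hydroxybenzaldehyde | O=Cc1ccc(OCc2ccccc2)cc1O | starting material |
| 8 | (3R)-5-(methoxymethoxy)-2,2-dimethyl-6-(oxiran-2-yl)chroman-3-ol (both oxirane epimers) | CC1(C)Oc2ccc(C3CO3)c(OCOC)c2C[C@H]1O | intermediate |
| 9 | 4-(benzyloxy)-2-{2-hydroxy-2-[(3R)-3-hydroxy-5-(methoxymethoxy)-2,2-dimethylchroman-6-yl]ethoxy}benzaldehyde (both carbinol epimers) | CC1(C)Oc2ccc(C(O)COc3cc(OCc4ccccc4)ccc3C=O)c(OCOC)c2C[C@H]1O | intermediate |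
| 10 | 4-(benzyloxy)-2-{2-[(3R)-3-hydroxy-5-(methoxymethoxy)-2,2-dimethylchroman-6-yl]-2-(4-methylbenzenesulfonyl)ethoxy}benzaldehyde (both epimers) | CC1(C)Oc2ccc(C(COc3cc(OCc4ccccc4)ccc3C=O)S(=O)(=O)c3ccc(C)cc3)c(OCOC)c2C[C@H]1O | intermediate |
| 11 | 4-(benzyloxy)-2-{2-[(3R)-3,5-dihydroxy-2,2-dimethylchroman-6-yl]-2-(4-methylbenzenesulfonyl)ethoxy}benzaldehyde (both epimers) | CC1(C)Oc2ccc(C(COc3cc(OCc4ccccc4)ccc3C=O)S(=O)(=O)c3ccc(C)cc3)c(O)c2C[C@H]1O | intermediate |
| 12 | 4-(benzyloxy)-2-{(2E)-2-[(3R)-3-hydroxy-2,2-dimethyl-5-oxo-3,4-dihydro-2H-chromen-6(5H)-ylidene]ethoxy}benzaldehyde | CC1(C)OC2=C(C[C@H]1O)C(=O)/C(=C/COc1cc(OCc3ccccc3)ccc1C=O)C=C2 | intermediate |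
| 13 | (3R)-7-(benzyloxy)-3-[(3R)-3,5-dihydroxy-2,2-dimethylchroman-6-yl]chroman-4-one | CC1(C)Oc2ccc([C@@H]3COc4cc(OCc5ccccc5)ccc4C3=O)c(O)c2C[C@H]1O | intermediate |
| 14 | (3R,4S)-7-(benzyloxy)-3-[(3R)-3,5-dihydroxy-2,2-dimethylchroman-6-yl]chroman-4-ol | CC1(C)Oc2ccc([C@@H]3COc4cc(OCc5ccccc5)ccc4[C@H]3O)c(O)c2C[C@H]1O | intermediate |
| 15 | (3R,4S)-3-[(3R)-3,5-dihydroxy-2,2-dimethylchroman-6-yl]chromane-4,7-diol | CC1(C)Oc2ccc([C@@H]3COc4cc(O)ccc4[C@H]3O)c(O)c2C[C@H]1O | target |

## Step count and risks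

Total step count: 9. Longest linear sequence: 9 steps (1 and 2 to 15); compound 7 is bought.

**Step 7.** The risks:
- 12 may tautomerise to the 2-(2-aryloxyvinyl)phenol or oligomerise before the electron-rich aldehyde forms the enaminol.
- C3 may drift in base.

The fallback sets out from 9 and comes back at 13. It keeps the same acyl anion and the same C3–C4 bond but uses a ketone as acceptor.
- MnO2 in CH2Cl2 oxidises only the benzylic carbinol of 9 to 4-(benzyloxy)-2-{2-[(3R)-3-hydroxy-5-(methoxymethoxy)-2,2-dimethylchroman-6-yl]-2-oxoethoxy}benzaldehyde F1.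
- A triazolylidene-catalysed intramolecular crossed aldehyde–ketone benzoin reaction closes ring C to 7-(benzyloxy)-3-hydroxy-3-[(3R)-3-hydroxy-5-(methoxymethoxy)-2,2-dimethylchroman-6-yl]chroman-4-one F2.
- Warm HCl/MeOH removes the MOM group and dehydrates the tertiary benzylic alcohol to 7-(benzyloxy)-3-[(3R)-3,5-dihydroxy-2,2-dimethylchroman-6-yl]-4H-chromen-4-one F3.
- L-Selectride (THF, −78 °C) reduces the chromone 1,4 to 13 together with (3S)-7-(benzyloxy)-3-[(3R)-3,5-dihydroxy-2,2-dimethylchroman-6-yl]chroman-4-one F4.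
- F4 is separated as a diastereomer and recycled by DBU equilibration.

**Step 8.** The risks:
- The bulky catalyst–borane complex must approach the face toward which the 3-aryl group leans, so the cis alcohol may compete.
- Any C3 epimer in 13 is carried through.

The fallback sets out from 13 and comes back at 14. It replaces direct trans reduction with a cis-selective dynamic kinetic resolution followed by inversion.
- TBSOTf/2,6-lutidine gives (3R)-7-(benzyloxy)-3-[(3R)-3,5-bis(tert-butyldimethylsilyloxy)-2,2-dimethylchroman-6-yl]chroman-4-one F5.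
- RuCl[(R,R)-TsDPEN](p-cymene) in HCO2H/Et3N reduces it with racemisation of C3 to (3R,4R)-7-(benzyloxy)-3-[(3R)-3,5-bis(tert-butyldimethylsilyloxy)-2,2-dimethylchroman-6-yl]chroman-4-ol F6. This step also repairs C3.
- Mitsunobu reaction with 4-nitrobenzoic acid (PPh3, DIAD) inverts C4 to (3R,4S)-7-(benzyloxy)-3-[(3R)-3,5-bis(tert-butyldimethylsilyloxy)-2,2-dimethylchroman-6-yl]chroman-4-yl 4-nitrobenzoate F7.
- K2CO3/MeOH gives (3R,4S)-7-(benzyloxy)-3-[(3R)-3,5-bis(tert-butyldimethylsilyloxy)-2,2-dimethylchroman-6-yl]chroman-4-ol F8.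
- TBAF/AcOH returns 14.

**Step 6.** The risks:
- The benzylic cation carries a β-aryloxy group and may lose a proton or fragment toward a benzofuran.
- The TFA stage may degrade the free-phenol sulfone.

The fallback sets out from 9 and comes back at 12 (and hence 13). It avoids protic acid and changes the way the quinone methide is released.
- TMSOTf/2,2'-bipyridyl in MeCN followed by water cleaves the aryl MOM ether under buffered conditions to 4-(benzyloxy)-2-{2-[(3R)-3,5-dihydroxy-2,2-dimethylchroman-6-yl]-2-hydroxyethoxy}benzaldehyde F9.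
- Boc2O (1 equiv) with iPr2NEt and catalytic DMAP acylates the phenol to tert-butyl (3R)-6-{2-[5-(benzyloxy)-2-formylphenoxy]-1-hydroxyethyl}-3-hydroxy-2,2-dimethylchroman-5-yl carbonate F10.
- Under the carbene conditions of step 7 with DBU as base, the benzylic alkoxide takes over the Boc group and the phenoxide expels tert-butyl carbonate. This gives 12, which cyclises to 13.

## Further compounds

F1 | step 7 | 4-(benzyloxy)-2-{2-[(3R)-3-hydroxy-5-(methoxymethoxy)-2,2-dimethylchroman-6-yl]-2-oxoethoxy}benzaldehyde | CC1(C)Oc2ccc(C(=O)COc3cc(OCc4ccccc4)ccc3C=O)c(OCOC)c2C[C@H]1O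
F2 | step 7 | 7-(benzyloxy)-3-hydroxy-3-[(3R)-3-hydroxy-5-(methoxymethoxy)-2,2-dimethylchroman-6-yl]chroman-4-one | CC1(C)Oc2ccc(C3(O)COc4cc(OCc5ccccc5)ccc4C3=O)c(OCOC)c2C[C@H]1O
F3 | step 7 | 7-(benzyloxy)-3-[(3R)-3,5-dihydroxy-2,2-dimethylchroman-6-yl]-4H-chromen-4-one | CC1(C)Oc2ccc(C3=COc4cc(OCc5ccccc5)ccc4C3=O)c(O)c2C[C@H]1O
F4 | step 7 | (3S)-7-(benzyloxy)-3-[(3R)-3,5-dihydroxy-2,2-dimethylchroman-6-yl]chroman-4-one | CC1(C)Oc2ccc([C@H]3COc4cc(OCc5ccccc5)ccc4C3=O)c(O)c2C[C@H]1O
F5 | step 8 | (3R)-7-(benzyloxy)-3-[(3R)-3,5-bis(tert-butyldimethylsilyloxy)-2,2-dimethylchroman-6-yl]chroman-4-one | CC1(C)Oc2ccc([C@@H]3COc4cc(OCc5ccccc5)ccc4C3=O)c(O[Si](C)(C)C(C)(C)C)c2C[C@H]1O[Si](C)(C)C(C)(C)C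
F6 | step 8 | (3R,4R)-7-(benzyloxy)-3-[(3R)-3,5-bis(tert-butyldimethylsilyloxy)-2,2-dimethylchroman-6-yl]chroman-4-ol | CC1(C)Oc2ccc([C@@H]3COc4cc(OCc5ccccc5)ccc4[C@@H]3O)c(O[Si](C)(C)C(C)(C)C)c2C[C@H]1O[Si](C)(C)C(C)(C)C
F7 | step 8 | (3R,4S)-7-(benzyloxy)-3-[(3R)-3,5-bis(tert-butyldimethylsilyloxy)-2,2-dimethylchroman-6-yl]chroman-4-yl 4-nitrobenzoate | CC1(C)Oc2ccc([C@@H]3COc4cc(OCc5ccccc5)ccc4[C@H]3OC(=O)c6ccc([N+](=O)[O-])cc6)c(O[Si](C)(C)C(C)(C)C)c2C[C@H]1O[Si](C)(C)C(C)(C)C
F8 | step 8 | (3R,4S)-7-(benzyloxy)-3-[(3R)-3,5-bis(tert-butyldimethylsilyloxy)-2,2-dimethylchroman-6-yl]chroman-4-ol | CC1(C)Oc2ccc([C@@H]3COc4cc(OCc5ccccc5)ccc4[C@H]3O)c(O[Si](C)(C)C(C)(C)C)c2C[C@H]1O[Si](C)(C)C(C)(C)C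
F9 | step 6 | 4-(benzyloxy)-2-{2-[(3R)-3,5-dihydroxy-2,2-dimethylchroman-6-yl]-2-hydroxyethoxy}benzaldehyde | CC1(C)Oc2ccc(C(O)COc3cc(OCc4ccccc4)ccc3C=O)c(O)c2C[C@H]1O
F10 | step 6 | tert-butyl (3R)-6-{2-[5-(benzyloxy)-2-formylphenoxy]-1-hydroxyethyl}-3-hydroxy-2,2-dimethylchroman-5-yl carbonate | CC1(C)Oc2ccc(C(O)COc3cc(OCc4ccccc4)ccc3C=O)c(OC(=O)OC(C)(C)C)c2C[C@H]1O
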